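The numbers in the tables stem from a simulated flask for an exercise; scatter was added.

One number held nearly still across the earlier runs. If the partner (charged at Pc, in mM) decays first-order while also adding to the substrate (charged at Sc, standing at S), the two competing losses share one clock. So ln(Sc/S) grows in step with the partner lost to decay, and the proportion r stays fixed. Once the substrate stops falling, and leaving aside the partner taken into bis adduct, that lost partner is Pc − (Sc − S), which gives r = ln(Sc/S) / (Pc − Sc + S).

| flask | substrate | partner | remark | time |
|---|---|---|---|---|
| oak | 20 mM | 84 mM | run made earlier |  |
| larch | 20 mM | 130 mM | run made earlier |  |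
| alder | 40 mM | 60 mM | run made earlier |  |
| flask | 20 mM | 60.0 mM |  | 15 min |

- oak (time / min: substrate / %, single product / %): 2.50: 70.3, 28.7; 5.00: 67.3, 31.6; 8.00: 67.0, 31.4; 10.0: 67.4, 32.3; 12.0: 66.4, 30.7
- larch (time / min: substrate / %, single product / %): 1.00: 70.5, 27.8; 2.00: 60.0, 38.4; 3.00: 56.2, 42.4; 6.00: 53.9, 43.5; 12.0: 54.1, 44.9
- alder (time / min: substrate / %, single product / %): 1.00: 85.6, 14.3; 2.00: 80.2, 19.3; 3.00: 78.5, 22.3; 6.00: 76.5, 21.2; 12.0: 76.7, 22.3

(readings scatter by 0.5 percentage points)

- the substrate standing at 15 min, as a percentage of the substrate charged
- the single product standing at 15 min, as a percentage of the substrate charged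
- the other mono adduct standing at 15 min, as a percentage of the substrate charged
- the bis adduct standing at 15 min, as a percentage of the substrate charged

- steps under discussion: partner -> decomposed reagent; partner + single product -> bis adduct; partner + other mono adduct -> bis adduct; substrate + partner -> single product; substrate + partner -> other mono adduct

I turned the settings in order. By hand, time should add nothing once S stands still, and oak's substrate moved 0.6 percentage points between 8.00 min and 12.0 min, against a scatter of 0.5 points. By hand, more partner should raise the logarithm but leave r alone: oak gave 0.00530 mM⁻¹ and larch 0.00508 mM⁻¹. By hand, substrate should enter through the subtracted term, and alder, with twice oak's substrate and also less partner, gave 0.00523 mM⁻¹. Their mean, 0.00521 mM⁻¹, a reading that carries the scatter, is what I call the capture ratio: the logarithmic fall of substrate per mM of partner lost to decay.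

For the flask I first froze the partner spent on substrate at nought, which gave 73.2% substrate. Putting that spending back gave 75.2%, and once more 75.1%. Larch's shortfall of 1 point stood too near the scatter to split between the minor species, so I committed to the substrate.

The forecast, reasoning that “the partner must be dying”, gave 75.2% substrate, 23.8% single product, 0.8% other mono adduct and 0.2% bis adduct.

The flask gave 75.3% substrate, 23.9% single product, 0.726% other mono adduct and 0.117% bis adduct, with 0% of the partner, the limiting reagent, left at 15.0 min.

    partner → decomposed reagent (k = 0.0130 s⁻¹)
    partner + single product → bis adduct (k = 0.00130 M⁻¹ s⁻¹)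
    partner + other mono adduct → bis adduct (k = 0.0290 M⁻¹ s⁻¹)
    substrate + partner → single product (k = 0.0650 M⁻¹ s⁻¹)
    substrate + partner → other mono adduct (k = 0.00210 M⁻¹ s⁻¹)

The flask's own substrate returned a capture ratio of 0.00516 mM⁻¹. Part of what held the bis adduct at 0.117% was the decay of the partner together with its falling level: the run without that decay held 4.97% bis adduct, and there the substrate stood at 6.30%. For the neighbour with 240 mM of partner, the capture ratio gave 30.9% substrate, and that flask held 31.2%.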